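**Plan**

1. Retrosynthesis: the enone is cut at C13=C14 (Horner–Wadsworth–Emmons) and the α-chain at C5=C6 (Wittig on a lactol), which leaves a cis-fused 2-oxabicyclo[3.3.0]octane whose oxolane ring joins O9 to C6. The ring bond C9–C10 is cut next (carbenoid C–H insertion), then C10–C11 (acylation of diazomethane) and C8–C12 (Michael addition of malonate to a γ-silyloxy enal).
2. Enabling feature: C9 is a carbinol carbon 1,3 to the C11 oxygen, and O9 lies four atoms from C6. With O9 and C6 tied in an oxolane (O–C9–C8–C7–C6), C9 is an ether CH2 whose C–H bond sits 1,5 to a carbenoid carbon C10 placed next to a C11 ketone. That C–H bond is activated by the ring oxygen and can be reached only on the face that gives the cis-fused bicycle.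
3. Forward order: Michael addition (C8–C12), oxolane acetal (temporary ring), half-ester salt and diazoketone (C10–C11), dirhodium-catalysed insertion (C9–C10, the only carbocycle), reduction, lactol, α-chain by Wittig, ω-chain by oxidation and olefination. The acetal ring is the only protecting device.
4. Stereochemistry: C8 comes from the organocatalyst. C9 is relayed from C8 by the cis ring fusion of the insertion. C12 settles by equilibration of a β-keto ester to the exo side, so all epimers at C12 and at the acetal carbon converge. C11 comes from hydride attack on the convex face; 5Z from the non-stabilised ylide; 13E from the phosphonate.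

Key step: step 5

Remark: atoms are called by prostanoid numbers (C1 = carboxyl carbon). (2E)-4-[(tert-Butyldimethylsilyl)oxy]but-2-enal is assumed to be a catalogue compound (otherwise two steps from (Z)-but-2-ene-1,4-diol). The acetal carbon C6 of the oxolane intermediates is carried as both anomers, since it ends as the sp2 carbon C6 of the target.

**Route**

Step 1
Reactants: 1 (2E)-4-[(tert-butyldimethylsilyl)oxy]but-2-enal; 2 dimethyl malonate
Product: 3 dimethyl 2-[(2R)-1-[(tert-butyldimethylsilyl)oxy]-4-oxobutan-2-yl]propanedioate
Conditions: (S)-2-{bis[3,5-bis(trifluoromethyl)phenyl][(trimethylsilyl)oxy]methyl}pyrrolidine (10 mol %), EtOH, 0 °C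
Reagents that add atoms: none
Why: Organocatalytic asymmetric Michael addition through an E-iminium ion of 1; the aryl(silyloxy)methyl group of the S catalyst shields one face, so malonate should add to the other face of C8 and give the 2R adduct, the only stereocentre that is bought.

Step 2
Reactants: 3 dimethyl 2-[(2R)-1-[(tert-butyldimethylsilyl)oxy]-4-oxobutan-2-yl]propanedioate
Product: 4 dimethyl 2-[(3R)-5-methoxyoxolan-3-yl]propanedioate
Conditions: camphor-10-sulfonic acid (5 mol %), MeOH, 0 °C → rt; Et3N quench
Reagents that add atoms: methanol, CO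
Why: Acid-catalysed methanolysis removes the silyl group and the freed C9 hydroxyl closes on the C6 oxocarbenium ion (acetalisation, 5-exo), which should be far faster than lactonisation onto the malonate; C8 is untouched and the acetal centre is lost again in step 7.

Step 3
Reactants: 4 dimethyl 2-[(3R)-5-methoxyoxolan-3-yl]propanedioate
Product: 5 potassium 3-methoxy-2-[(3R)-5-methoxyoxolan-3-yl]-3-oxopropanoate
Conditions: KOH (1.0 equiv), THF/H2O, 0 °C; evaporation, azeotropic drying with toluene
Reagents that add atoms: potassium hydroxide, [K+].[OH-]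
Why: Saponification of a malonate diester stops at the half-ester because the carboxylate deactivates its neighbour; C12 becomes a stereocentre without control, which is harmless because it is epimerisable again in 8, and the salt is not acidified so that the acetal survives.

Step 4
Reactants: 5 potassium 3-methoxy-2-[(3R)-5-methoxyoxolan-3-yl]-3-oxopropanoate
Product: 7 methyl 4-diazo-2-[(3R)-5-methoxyoxolan-3-yl]-3-oxobutanoate, via acid chloride 6 (not isolated)
Conditions: (COCl)2 (1.05 equiv), N,N-dimethylformamide (cat.), CH2Cl2, 0 °C; then CH2N2 (3 equiv), Et2O, 0 °C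
Reagents that add atoms: diazomethane, C=[N+]=[N-]
Why: Acylation of diazomethane by an acid chloride (first half of the Arndt–Eistert sequence); the chloride is made from the potassium salt so that no HCl meets the acetal, a second equivalent of diazomethane takes up the HCl of the acylation, and no stereocentre is formed.

Step 5
Reactants: 7 methyl 4-diazo-2-[(3R)-5-methoxyoxolan-3-yl]-3-oxobutanoate
Product: 8 methyl (3aR,4R,6aS)-2-methoxy-5-oxohexahydro-2H-cyclopenta[b]furan-4-carboxylate
Conditions: Rh2(OAc)4 (1 mol %), CH2Cl2, 40 °C, slow addition of 7; then chromatography on silica gel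
Reagents that add atoms: none
Why: Loss of N2 from 7 at dirhodium tetraacetate should give an electrophilic carbenoid at C10 (by nature the nucleophilic α-carbon of the C11 ketone), which inserts through a concerted, asynchronous three-centre transition state with hydride-like transfer into the C9–H bond five atoms away; the closest known reaction type is the dirhodium-catalysed intramolecular 1,5 C–H insertion of α-diazo ketones to cyclopentanones, for which a C–H bond next to an ether oxygen is the preferred site. The cyclopentane is closed in the 1,5 (five-membered ring forming) insertion mode and is fused to the oxolane that already joins O9 to C6, giving the 2-oxabicyclo[3.3.0]octane core. C9 (C6a) is set by the ring: the carbenoid hangs from C8 and can reach only the C9–H on its own face, and insertion goes with retention, so only the cis-fused bicycle with O9 cis to C7 can form. C12 (C4) is an epimerisable β-keto ester centre and should settle on silica in the exo orientation, trans to C7 on the convex face, so both C12 epimers of 7 converge. The step needs site selectivity for C9–H over C7–H (also 1,5), over the acetal C6–H (1,6) and over attack on the ring oxygen; this should be secured by the α-oxygen activation of C9–H, the inductive deactivation of C7–H by the neighbouring acetal carbon, the preference for five-membered ring formation, and the strained bridged bicycle that an oxonium ylide at the ring oxygen would need.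

Step 6
Reactants: 8 methyl (3aR,4R,6aS)-2-methoxy-5-oxohexahydro-2H-cyclopenta[b]furan-4-carboxylate
Product: 10 (3aR,4S,5R,6aS)-4-(hydroxymethyl)-2-methoxyhexahydro-2H-cyclopenta[b]furan-5-ol, via hydroxy ester 9 (not isolated)
Conditions: LiBH4 (4 equiv), THF/MeOH (20:1), −40 °C → rt; pH 7 phosphate buffer
Reagents that add atoms: none
Why: Borohydride reduction of the ketone at low temperature and of the ester of 9 on warming; hydride should reach C11 from the convex face of the cis-fused bicycle, opposite the oxolane ring, to give the 5R (11α) alcohol trans to the C12 substituent, and the acetal is not touched.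

Step 7
Reactants: 10 (3aR,4S,5R,6aS)-4-(hydroxymethyl)-2-methoxyhexahydro-2H-cyclopenta[b]furan-5-ol
Product: 11 (3aR,4S,5R,6aS)-4-(hydroxymethyl)hexahydro-2H-cyclopenta[b]furan-2,5-diol
Conditions: 1 M HCl/THF (1:1), rt; NaHCO3
Reagents that add atoms: water, O
Why: Mild acid hydrolysis of the methyl acetal frees the lactol, the masked C6 aldehyde; no stereocentre of the target is affected.

Step 8
Reactants: 11 (3aR,4S,5R,6aS)-4-(hydroxymethyl)hexahydro-2H-cyclopenta[b]furan-2,5-diol; 12 (4-carboxybutyl)triphenylphosphonium bromide
Product: 13 (5Z)-7-[(1R,2S,3R,5S)-3,5-dihydroxy-2-(hydroxymethyl)cyclopentyl]hept-5-enoic acid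
Conditions: 12 (5 equiv), KOtBu (10 equiv), THF, 0 °C → rt; work-up at pH 4
Reagents that add atoms: none
Why: Wittig olefination of the lactol through its hydroxy-aldehyde form with a non-stabilised potassium ylide, which should give the 5Z alkene under kinetic control; the free hydroxyls are carried as alkoxides by the excess of ylide.

Step 9
Reactants: 13 (5Z)-7-[(1R,2S,3R,5S)-3,5-dihydroxy-2-(hydroxymethyl)cyclopentyl]hept-5-enoic acid
Product: 14 (5Z)-7-[(1R,2R,3R,5S)-2-formyl-3,5-dihydroxycyclopentyl]hept-5-enoic acid
Conditions: 2,2,6,6-tetramethylpiperidin-1-oxyl (10 mol %), PhI(OAc)2 (1.1 equiv), CH2Cl2/MeCN (4:1), 0 °C → rt; crude 14 used at once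
Reagents that add atoms: none
Why: Oxoammonium-mediated oxidation is selective for the primary carbinol over the two secondary ones and leaves the Z-alkene and the acid alone; the aldehyde on the β-face cannot form a lactol with the α-face C9 hydroxyl, and the all-trans C12 centre is the thermodynamic one.

Step 10
Reactants: 14 (5Z)-7-[(1R,2R,3R,5S)-2-formyl-3,5-dihydroxycyclopentyl]hept-5-enoic acid; 15 dimethyl (2-oxoheptyl)phosphonate
Product: 16 15-keto-PGF2α
Conditions: 15 (1.5 equiv), LiCl (3 equiv), iPr2NEt (3 equiv), MeCN, 0 °C → rt; work-up at pH 4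
Reagents that add atoms: none
Why: Horner–Wadsworth–Emmons olefination with a β-keto phosphonate under LiCl/amine conditions, mild enough for a β-hydroxy aldehyde, should give the 13E enone; the excess amine carries the carboxylic acid as its salt.

**Compound list**

1 | (2E)-4-[(tert-butyldimethylsilyl)oxy]but-2-enal | O=C/C=C/CO[Si](C)(C)C(C)(C)C | starting material
2 | dimethyl malonate (dimethyl propanedioate) | COC(=O)CC(=O)OC | starting material
3 | dimethyl 2-[(2R)-1-[(tert-butyldimethylsilyl)oxy]-4-oxobutan-2-yl]propanedioate | COC(=O)C(C(=O)OC)[C@@H](CC=O)CO[Si](C)(C)C(C)(C)C | intermediate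
4 | dimethyl 2-[(3R)-5-methoxyoxolan-3-yl]propanedioate (both anomers) | COC(=O)C(C(=O)OC)[C@@H]1COC(OC)C1 | intermediate
5 | potassium 3-methoxy-2-[(3R)-5-methoxyoxolan-3-yl]-3-oxopropanoate (both epimers at C2, both anomers) | COC(=O)C(C(=O)[O-])[C@@H]1COC(OC)C1.[K+] | intermediate
6 | methyl 3-chloro-2-[(3R)-5-methoxyoxolan-3-yl]-3-oxopropanoate (acid chloride) | COC(=O)C(C(Cl)=O)[C@@H]1COC(OC)C1 | intermediate
7 | methyl 4-diazo-2-[(3R)-5-methoxyoxolan-3-yl]-3-oxobutanoate | COC(=O)C(C(=O)C=[N+]=[N-])[C@@H]1COC(OC)C1 | intermediate
8 | methyl (3aR,4R,6aS)-2-methoxy-5-oxohexahydro-2H-cyclopenta[b]furan-4-carboxylate | COC(=O)[C@@H]1[C@@H](CC(OC)O2)[C@@H]2CC1=O | intermediate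
9 | methyl (3aR,4R,5R,6aS)-5-hydroxy-2-methoxyhexahydro-2H-cyclopenta[b]furan-4-carboxylate | COC(=O)[C@@H]1[C@@H](CC(OC)O2)[C@@H]2C[C@H]1O | intermediate
10 | (3aR,4S,5R,6aS)-4-(hydroxymethyl)-2-methoxyhexahydro-2H-cyclopenta[b]furan-5-ol | OC[C@@H]1[C@@H](CC(OC)O2)[C@@H]2C[C@H]1O | intermediate
11 | (3aR,4S,5R,6aS)-4-(hydroxymethyl)hexahydro-2H-cyclopenta[b]furan-2,5-diol | OC[C@@H]1[C@@H](CC(O)O2)[C@@H]2C[C@H]1O | intermediate
12 | (4-carboxybutyl)triphenylphosphonium bromide | OC(=O)CCCC[P+](c1ccccc1)(c1ccccc1)c1ccccc1.[Br-] | starting material
13 | (5Z)-7-[(1R,2S,3R,5S)-3,5-dihydroxy-2-(hydroxymethyl)cyclopentyl]hept-5-enoic acid | OC[C@@H]1[C@@H](C/C=C\CCCC(=O)O)[C@@H](O)C[C@H]1O | intermediate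
14 | (5Z)-7-[(1R,2R,3R,5S)-2-formyl-3,5-dihydroxycyclopentyl]hept-5-enoic acid | O=C[C@@H]1[C@@H](C/C=C\CCCC(=O)O)[C@@H](O)C[C@H]1O | intermediate
15 | dimethyl (2-oxoheptyl)phosphonate | CCCCCC(=O)CP(=O)(OC)OC | starting material
16 | 15-keto-PGF2α, (5Z)-7-[(1R,2R,3R,5S)-3,5-dihydroxy-2-[(1E)-3-oxooct-1-en-1-yl]cyclopentyl]hept-5-enoic acid | CCCCCC(=O)/C=C/[C@@H]1[C@@H](C/C=C\CCCC(=O)O)[C@@H](O)C[C@H]1O | target

Total step count: 10
Longest linear sequence: 10 steps (from 1 and 2 to 16)

**Steps most likely to fail**

Step 5 (ring closure). The carbenoid may be diverted from 1,5-insertion at C9–H: attack on the ring oxygen followed by a 1,2-shift, insertion at the acetal C–H or at C7–H, or carbene dimerisation would each lower the share of the wanted closure. The fallback gives up the C–H insertion and builds the same bicycle by aldol chemistry. It cannot set out from 7 or any earlier numbered compound, because all of them carry C9 as an ether CH2 that only a C–H functionalisation can join to C10; it therefore starts from commercial 2,5-dimethoxytetrahydrofuran and comes back to the route at 10. Hydrolysis in hot water should give succinaldehyde F1. L-Proline (2 mol %, EtOAc) and then dibenzylammonium trifluoroacetate should dimerise it by aldol addition and aldol condensation to (3aR,6aS)-2-hydroxy-3,3a,6,6a-tetrahydro-2H-cyclopenta[b]furan-5-carbaldehyde F2, whose formyl carbon is excised later. Amberlyst 15 in MeOH should give the methyl acetal F3. VinylMgBr with CuBr·SMe2 and Me3SiCl (THF, −78 °C) should add the vinyl group to C12 on the convex face and trap the enolate as the silyl enol ether F4. Ozonolysis of both double bonds (CH2Cl2/MeOH, −78 °C) followed by NaBH4 should give 10.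

Step 6 (reduction). Poor facial selectivity in the hydride addition to the C11 ketone is possible: the exo ester at C12 screens the convex face that the bicycle otherwise favours, so attack from the concave face may compete and give the 11β carbinol. The fallback replaces substrate control by catalyst control. It sets out from 8 and comes back at 10 through 9, and makes no compound outside the list (entry F0). A Noyori-type asymmetric hydrogenation of the β-keto ester with dynamic kinetic resolution ([RuCl(C6H6)((R)-BINAP)]Cl, H2 50 bar, CH2Cl2, 50 °C) should deliver the trans hydroxy ester 9. The R ligand is the one expected to match, by analogy with 2-oxocyclopentanecarboxylates, and the fast enolisation at C12 feeds both epimers into one product. LiBH4 in THF should then reduce isolated 9 to 10.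

Step 9 (oxidation, with its consequence for step 10). On the polar triol acid, chemoselectivity may be lost through over-oxidation or attack on a secondary carbinol, and the unprotected β-hydroxy aldehyde may suffer β-elimination of the C11 hydroxyl or epimerisation at C12 before or during the olefination. The fallback changes the order of the chains and carries C15 as a carbinol. It sets out from 10 and comes back at 16.
- The same oxoammonium oxidation on the neutral acetal diol 10 should give (3aR,4R,5R,6aS)-5-hydroxy-2-methoxyhexahydro-2H-cyclopenta[b]furan-4-carbaldehyde F5.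
- Olefination with 15 (LiCl, iPr2NEt, MeCN) should give the enone acetal F6.
- Luche reduction (NaBH4, CeCl3·7H2O, MeOH, −78 °C) should give the allylic alcohols F7 as both C15 epimers, which makes the ω-chain compatible with the ylide.
- 1 M HCl/THF should give the lactol F8.
- Wittig reaction with 12 and KOtBu should give PGF2α together with its C15 epimer F9.
- 2,3-Dichloro-5,6-dicyano-1,4-benzoquinone in dioxane should oxidise only the allylic C15 carbinol, so both epimers converge on 16.

Further compounds
F1 | step 5 | succinaldehyde (butanedial) | O=CCCC=O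
F2 | step 5 | (3aR,6aS)-2-hydroxy-3,3a,6,6a-tetrahydro-2H-cyclopenta[b]furan-5-carbaldehyde | O=CC1=C[C@@H](CC(O)O2)[C@@H]2C1
F3 | step 5 | (3aR,6aS)-2-methoxy-3,3a,6,6a-tetrahydro-2H-cyclopenta[b]furan-5-carbaldehyde | O=CC1=C[C@@H](CC(OC)O2)[C@@H]2C1
F4 | step 5 | {[(3aR,4R,6aS)-4-ethenyl-2-methoxyhexahydro-5H-cyclopenta[b]furan-5-ylidene]methoxy}trimethylsilane | C=C[C@@H]1[C@@H](CC(OC)O2)[C@@H]2CC1=CO[Si](C)(C)C
F0 | step 6 | none | none
F5 | step 9 | (3aR,4R,5R,6aS)-5-hydroxy-2-methoxyhexahydro-2H-cyclopenta[b]furan-4-carbaldehyde | O=C[C@@H]1[C@@H](CC(OC)O2)[C@@H]2C[C@H]1O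
F6 | step 9 | (1E)-1-[(3aR,4R,5R,6aS)-5-hydroxy-2-methoxyhexahydro-2H-cyclopenta[b]furan-4-yl]oct-1-en-3-one | CCCCCC(=O)/C=C/[C@@H]1[C@@H](CC(OC)O2)[C@@H]2C[C@H]1O
F7 | step 9 | (3aR,4R,5R,6aS)-4-[(1E)-3-hydroxyoct-1-en-1-yl]-2-methoxyhexahydro-2H-cyclopenta[b]furan-5-ol (both C3' epimers) | CCCCCC(O)/C=C/[C@@H]1[C@@H](CC(OC)O2)[C@@H]2C[C@H]1O
F8 | step 9 | (3aR,4R,5R,6aS)-4-[(1E)-3-hydroxyoct-1-en-1-yl]hexahydro-2H-cyclopenta[b]furan-2,5-diol (both C3' epimers) | CCCCCC(O)/C=C/[C@@H]1[C@@H](CC(O)O2)[C@@H]2C[C@H]1O
F9 | step 9 | PGF2α with its C15 epimer, (5Z)-7-[(1R,2R,3R,5S)-3,5-dihydroxy-2-[(1E)-3-hydroxyoct-1-en-1-yl]cyclopentyl]hept-5-enoic acid | CCCCCC(O)/C=C/[C@@H]1[C@@H](C/C=C\CCCC(=O)O)[C@@H](O)C[C@H]1O
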